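(All runs were generated by integration with constants of no real substance, noise included.)

1. Read from Tuesday's run how fast target falls; its rise lies before the first reading.

- Tuesday's: starting material 0.10 M; partner 0.36 M; second substrate 0.20 M; run made earlier
- flask: starting material 0.20 M; partner 0.360 M; second substrate 0.200 M; time 5.0 h

- Tuesday's (time / min: target / %): 12.0: 19.1; 25.0: 17.2; 40.0: 16.0; 50.0: 15.7; 60.0: 12.4; 80.0: 12.8; 90.0: 11.5

(scatter of a reading: 1 percentage point)

- the best time, 5.0 h at the latest, for target
- the amount of target, in percent of the starting material charged, at that time
- the first time at which target reaches 4.4%, in the same percent, in min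



2. In Tuesday's run, between 12.0 min and 90.0 min, the readings of target go from 19.1% to 11.5%. So it falls at 0.00650 /min, and this share lost per minute is the fall constant, a first-order decay constant read from readings with their scatter. It means a half-life of 107 min.

3. While the fall constant stays steady, the rate of loss slows as target shrinks, by a factor of two each half-life. This flask's 5.0 h holds 2.80 of Tuesday's half-lives, so at Tuesday's fall constant I reckon that target in this flask keeps 14.2% of its peak.

4. This flask holds twice Tuesday's starting material. If the fall constant goes in proportion to the charge of starting material, it becomes 0.0130 /min and I reckon that target keeps 2.02%. I commit to that range, with the peak before 12.0 min.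

5. The forecast, which stands at the slow end of my range in holding that “decay should barely change”, gave 18.5% at 0.12 h, and the level asked after 1 min.

6. This flask peaks at 14.7% at 0.0557 h and reaches the level asked after 0.219 min.

    starting material + partner ⇌ target (K = 49.0 /M, k = 0.0110 /M/s)
    second substrate + partner ⇌ second product (K = 3.80 /M, k = 0.00500 /M/s)
    target ⇌ isomer of the product (K = 1.60, k = 0.0120 /s)
    starting material + target → side product (k = 0.0250 /M/s)
    partner → decomposed reagent (k = 0.00160 /s)

From 2.50 h to 5.00 h this flask's target falls from 3.07% to 0.711%, a fall constant of 0.00975 /min, above Tuesday's and below my upper figure. In the neighbour flask with 0.050 M of starting material, the 14.2% kept at Tuesday's fall constant reckons its peak of 23.8% down to 3.38%, and that flask ends at 2.19%. In this flask at 0.138 h, the step from starting material + target to side product has a half-life for target of 0.13 h, shorter than the 5.0 h, while target is made at 0.900 of the rate it is used, each step taken net. At 5.00 h that ratio is 0.621, and side product holds 93.8% of the starting material charged.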